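A run that stops short tempts one to ask what died in the flask, but I first wrote the balance of the coupling partner, taking one partner for each product formed.

| setting | midnight | flask |
|---|---|---|
| left-handed substrate | 0.80 M | 0.80 M |
| right-handed substrate | 0.80 M | 0.80 M |
| coupling partner | 1.6 M | 2.40 M |
| catalyst | 3.3 mM | 3.3 mM |
| remark | run made earlier |  |
| time |  | 1.5 h |

- midnight (time / min: left-handed product / %, right-handed product / %, left-handed substrate / %): 20.0: 41, 19, 18; 40.0: 49, 24, 13; 50.0: 50, 25, 13; 80.0: 53, 25, 11

(each reading ± 1.5 percentage points)

- excess of left-handed product over right-handed product in the product at 5.0 min
- excess of left-handed product over right-handed product in the product at 1.5 h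
- part of the left-handed substrate and right-handed substrate charged together that has reacted at 1.5 h

- catalyst is single-handed; left-handed substrate and right-handed substrate are mirror images of each other, charged as a racemate, each of them at the stated concentration
- an excess is below zero if the other one leads

In the midnight run the partner was charged level with the two substrates together. At its last reading, 80.0 min, the products stood at 53% and 25%. So I kept 22.0%: the part of the partner's charge standing in no product, the lost share. That figure is a reading and carries their scatter, and the readings cannot say whether that part was destroyed or still waiting.

For the new flask I asked what remains of the partner's charge after the lost share, per substrate charged, and which numbers that budget needs. The catalyst charge is the same in both flasks and does not enter the balance. A scatter of 1.5 percentage points on both products in the same direction moves the budget by 4.5 points. If the loss were a fixed amount and not a share, the budget would rise by 11 points. The partner's charge counts in full, in proportion. The budget itself came to 117%, a margin of 17.0%, so I expected the substrates to be the limiting reagent in this flask, with no ceiling from the partner below their charge.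

The forecast gave 37%, 34% and 91%, remarking “The order is untested, so the low side is wide”. The flask gave 36.5%, 27.7% and 96.4%.

    coupling partner + catalyst + left-handed substrate → catalyst + left-handed product (k = 0.360 M⁻² s⁻¹)
    coupling partner + catalyst + right-handed substrate → catalyst + right-handed product (k = 0.140 M⁻² s⁻¹)
    coupling partner → decomposition product (k = 6.90 × 10⁻⁶ s⁻¹)
    left-handed substrate ⇌ right-handed substrate (k = 6.30 × 10⁻⁴ s⁻¹)
    coupling partner → decomposed reagent (k = 9.20 × 10⁻⁵ s⁻¹)

The flask's conversion of 96.4% at 1.50 h stayed under the budget of 117%, with 17% of the partner's charge still present. Decomposed reagent and decomposition product together then held 18.3% of that charge, so with the partner still present 35.7% of it stood in no product, against the lost share of 22.0% read in the midnight run at 80.0 min. In the neighbour flask charged with 0.60 M of partner, the same lost share gives a budget of 29.2% of the substrates. That neighbour reached 34.2% conversion, with 0.39% of its partner left.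

The data were generated by integration with made-up constants, noise included.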